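At 2.5 h, the time of reading, what you want to know is how much of the early pace is left, so work with that fraction and not with the target made.

| flask | substrate | partner | initiator | temperature | remark | time |
|---|---|---|---|---|---|---|
| theta | 0.10 M | 1.8 equiv | 10 mol% | 90 °C | run made earlier |  |
| autumn | 0.050 M | 1.80 equiv | 10 mol% | 130 °C |  | 2.5 h |
| winter | 0.050 M | 1.80 equiv | 10 mol% | 75 °C |  | 2.5 h |
| spring | 0.050 M | 1.80 equiv | 10 mol% | 50 °C |  | 2.5 h |
| noon | 0.050 M | 1.80 equiv | 10 mol% | 90 °C |  | 2.5 h |
| midnight | 0.050 M | 1.80 equiv | 10 mol% | 120 °C |  | 2.5 h |

theta run (percent of the substrate charged)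

| time / min | target / % |
|---|---|
| 2.00 | 2.2 |
| 6.00 | 7.7 |
| 10.0 | 11.7 |
| 15.0 | 14.6 |
| 25.0 | 21.4 |
| 30.0 | 23.9 |

(readings scatter by 0.5 percentage points)

- the earlier runs do not show what temperature does; that part of a forecast is a guess
- no earlier run changes the charge of initiator; that part of a forecast is a guess

- ranking by amount of target, in percent of the substrate charged, from high to low, at 2.5 h (autumn / winter / spring / noon / midnight)
- the same order at 20 h (autumn / winter / spring / noon / midnight)
- the amount of target, in percent of the substrate charged of the flask you put first, at 2.5 h
- the amount of target, in percent of the substrate charged of the flask you put last, at 2.5 h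

Start with the main step alone, target forming at a steady pace. Between 2.00 min and 10.0 min the theta run gains 0.0119 min⁻¹ of its charge per minute, and at that pace 2.5 h would give 178%, more than the whole charge.

So add one process, the fading. Between 15.0 min and 30.0 min the theta run gains 0.00620 min⁻¹ per minute, which is 52.1% of the early pace. If the pace falls exponentially, the time in which it drops by a factor e, the fading time, is 25.4 min. This is a reading, and the scatter of 0.5 percentage points loosens it. What theta has still to make after its last reading is the pace at that moment times the fading time, so the theta ceiling is 35.6%.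

Now the rest, all of it my own guess. Noon has the temperature of theta, so I keep the fading time, and 2.5 h is longer than it: the fraction left is 0.272%, and noon reads at its ceiling. But noon is more dilute. If chains start from the initiator and end in pairs, the pace per unit of charge goes with the square root of concentration, which puts noon at 25.2%. Temperature is unmeasured, so I give no number for the other flasks. I guess noon first and spring last at 2.5 h, with winter ahead at 20 h.

The forecast gives noon > winter > midnight > autumn > spring at 2.5 h and winter > noon > spring > midnight > autumn at 20 h, with 18% and 2% for its first and last flasks, holding that “hotter flasks burn out early at lower plateaus”, and for noon my figure lies above its own.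

The simulation gives noon > winter > midnight > autumn > spring at 2.5 h and winter > noon > midnight > spring > autumn at 20 h, with 26.8% in noon and 2.11% in spring.

    substrate + target → side product (k = 0.0460 M⁻¹ min⁻¹, Ea = 66.0 kJ mol⁻¹)
    2 substrate → self-condensation product (k = 0.160 M⁻¹ min⁻¹, Ea = 73.0 kJ mol⁻¹)
    2 first chain carrier → ended chains (k = 4.80 × 10⁶ M⁻¹ s⁻¹, Ea = 16.0 kJ mol⁻¹)
    substrate + second chain carrier → by-product + first chain carrier (k = 2.10 × 10⁵ M⁻¹ min⁻¹, Ea = 38.0 kJ mol⁻¹)
    partner → decomposed reagent (k = 0.0260 min⁻¹, Ea = 121 kJ mol⁻¹)
    substrate + initiating radical → capped initiator + first chain carrier (k = 1.80 × 10⁵ M⁻¹ s⁻¹, Ea = 20.0 kJ mol⁻¹)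
    initiator → 2 initiating radical (k = 0.00100 min⁻¹, Ea = 120 kJ mol⁻¹)
    partner + first chain carrier ⇌ target + second chain carrier (K = 4.00, k = 40000 M⁻¹ min⁻¹, Ea = 50.0 kJ mol⁻¹, ΔH = −61.0 kJ mol⁻¹)
    (constants at 90 °C)

The fading time put the theta ceiling at 35.6%, and the theta run carried on to 2.5 h stands at 34.7%; for noon, the fading time with the square root gave 25.2%, and the flask holds 26.8%. At 2.5 h noon still has 19% of its substrate and 0.97% of its partner, the first of its charges to run out. The main reason for so low a figure is the step from two first chain carriers to ended chains: with that step struck out, noon holds 97.9% of target in place of 26.8%.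

The readings are calculated with constants of no real substance; scatter was added.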